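**Retrosynthetic overview**
- The target is unmasked last from its 8‑O‑methyl, O‑triethylsilyl precursor with BCl3.
- Key disconnection, C3–C1' (lactone carbon to side chain): a nickel‑hydride, enantioconvergent radical coupling of a racemic 3‑bromo‑dihydroisocoumarin (the HBr adduct of 6,8‑dimethoxyisocoumarin) with a terminal olefin, which sets 3R.
- The olefin comes from a Weinreb ketone synthesis on the product of copper‑catalysed hexyl Grignard opening of methyl (R)‑glycidate (6'R from the chiral pool).
- The isocoumarin comes from lateral lithiation, formylation and enol‑lactonisation of methyl 2,4‑dimethoxy‑6‑methylbenzoate, made from methyl orsellinate, itself from two methyl acetoacetate.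
- Ring order: benzene ring first (step 1), lactone ring second (step 3); C3 becomes sp3 and stereodefined only in the key step.

The sense of induction on this new cyclic substrate is to be established on the first run; whichever ligand enantiomer delivers 3R is used with nothing else changed.

**Route**

Step 1
Reactants: 1 methyl acetoacetate (two molecules)
Product: 3 methyl 2,4-dihydroxy-6-methylbenzoate (methyl orsellinate), via triketo ester 2 (not isolated)
Conditions: NaH (1.0 equiv), THF, 0 °C; n-BuLi (1.0 equiv), −78 °C → reflux, 16 h; aq. HCl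
Reagents that add atoms: none
Why: Claisen acylation of the acetoacetate dianion (γ‑carbon) by the ester of a second acetoacetate gives methyl 3,5,7‑trioxooctanoate, whose intramolecular aldol condensation and dehydration aromatise to the resorcylate (biomimetic polyketide cyclisation); no stereocentre.

Step 2
Reactants: 3 methyl 2,4-dihydroxy-6-methylbenzoate
Product: 4 methyl 2,4-dimethoxy-6-methylbenzoate
Conditions: MeI (4 equiv), K2CO3 (4 equiv), DMF, 60 °C
Reagents that add atoms: iodomethane CI
Why: Williamson O‑methylation of both phenols (the hydrogen‑bonded 2‑OH needs the excess and warmth); the 4‑OMe becomes the 6‑OMe of the target and the 2‑OMe masks the future 8‑OH.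

Step 3
Reactants: 4 methyl 2,4-dimethoxy-6-methylbenzoate; 5 N,N-dimethylformamide
Product: 7 6,8-dimethoxy-1H-isochromen-1-one (6,8-dimethoxyisocoumarin), via aldehyde ester 6 (not isolated)
Conditions: LiN(i-Pr)2 (1.2 equiv), THF, −78 °C; 5 (2 equiv), −78 → 0 °C; then 3 M HCl, 50 °C
Reagents that add atoms: none
Why: Lateral (benzylic) lithiation of the doubly ortho‑substituted toluate, C‑formylation with DMF (the hemiaminal alkoxide prevents over‑addition) and acid‑catalysed enol‑lactonisation of the aldehyde ester with loss of MeOH give the isocoumarin; no stereocentre.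

Step 4
Reactants: 8 methyl (2R)-oxirane-2-carboxylate (methyl (R)-glycidate); 9 hexylmagnesium bromide (1.3 equiv)
Product: 11 methyl (2R)-2-(triethylsilyloxy)nonanoate, via magnesium alkoxide 10 (not isolated)
Conditions: CuBr·SMe2 (10 mol%), THF, −40 °C; then Et3SiCl (2 equiv), imidazole (2 equiv), DMF, −40 °C → rt
Reagents that add atoms: chlorotriethylsilane CC[Si](Cl)(CC)CC
Why: Copper‑catalysed SN2 opening of the glycidic ester at its unsubstituted C3 by the Grignard‑derived cuprate is faster than ester addition at −40 °C, so C2 keeps the R configuration of the chiral‑pool epoxide, and the magnesium alkoxide is O‑silylated in the same flask.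

Step 5
Reactants: 11 methyl (2R)-2-(triethylsilyloxy)nonanoate; 12 but-3-enylmagnesium bromide (1.6 equiv)
Product: 14 (6R)-6-(triethylsilyloxy)tridec-1-en-5-one, via Weinreb amide 13 (not isolated)
Conditions: MeNH(OMe)·HCl (1.5 equiv), i-PrMgCl (3.0 equiv), THF, −20 °C; then 12, −20 → 0 °C; sat. NH4Cl
Reagents that add atoms: none
Why: Weinreb ketone synthesis: the chloromagnesium amide turns the ester into the N‑methoxy‑N‑methylamide and the Grignard adds once to a chelated tetrahedral intermediate that collapses to the ketone only on work‑up; the α‑silyloxy centre is not enolised and stays R.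

Step 6
Reactants: 7 6,8-dimethoxy-1H-isochromen-1-one (1.3 equiv); 14 (6R)-6-(triethylsilyloxy)tridec-1-en-5-one
Product: 16 (3R)-6,8-dimethoxy-3-[(6R)-5-oxo-6-(triethylsilyloxy)tridecyl]isochroman-1-one, via bromolactone 15 (not isolated)
Conditions: a) HBr (anhydrous, 1.5 equiv), CH2Cl2, 0 °C, 1 h, volatiles removed in vacuo; b) NiBr2·glyme (10 mol%), 2,2'-isopropylidenebis(4-phenyl-2-oxazoline) (12 mol%, enantiomer that gives the 3R lactone), (EtO)3SiH (2.0 equiv), K3PO4·H2O (2.0 equiv), THF/DMA 1:1, 0 °C → rt, bromolactone added last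
Reagents that add atoms: none
Why: Proposed new method: HBr adds across the enol‑lactone C3=C4 bond (H to C4, Br to the oxygen‑bearing C3, as HBr adds to vinyl esters) to give the racemic α‑bromoalkyl ester; the chiral bis(oxazoline) nickel hydride adds anti‑Markovnikov to the olefin to give a primary alkylnickel, which abstracts the bromine atom from either enantiomer of the bromolactone to give the same planar α‑acyloxy C3 radical; capture of this radical at the chiral nickel centre and C–C reductive elimination forge C3–C1' and set 3R under catalyst control (the 6'R centre is remote). The closest known reaction type is the nickel‑hydride enantioconvergent hydroalkylation of olefins with racemic open‑chain α‑bromoalkyl esters and related α‑halo carbonyl‑type electrophiles; the cyclic, lactone‑type electrophile is the untested extension.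

Step 7
Reactants: 16 (3R)-6,8-dimethoxy-3-[(6R)-5-oxo-6-(triethylsilyloxy)tridecyl]isochroman-1-one
Product: 17 (3R)-8-hydroxy-3-[(6R)-6-hydroxy-5-oxotridecyl]-6-methoxyisochroman-1-one (target)
Conditions: BCl3 (4 equiv), CH2Cl2, −78 → 0 °C; then MeOH/H2O, 0 °C → rt
Reagents that add atoms: none
Why: Chelation‑directed Lewis‑acid ether cleavage: BCl3 bound to the lactone C=O cleaves only the peri 8‑OMe through a six‑membered boron chelate, leaves the 6‑OMe, and also removes the triethylsilyl ether (completed by the HCl/MeOH formed on quench); neither stereocentre is touched.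

**Compound list**
1 | methyl acetoacetate (methyl 3-oxobutanoate) | CC(=O)CC(=O)OC | starting material
2 | methyl 3,5,7-trioxooctanoate | CC(=O)CC(=O)CC(=O)CC(=O)OC | intermediate
3 | methyl 2,4-dihydroxy-6-methylbenzoate (methyl orsellinate) | COC(=O)c1c(C)cc(O)cc1O | intermediate
4 | methyl 2,4-dimethoxy-6-methylbenzoate | COC(=O)c1c(C)cc(OC)cc1OC | intermediate
5 | N,N-dimethylformamide | CN(C)C=O | starting material
6 | methyl 2,4-dimethoxy-6-(2-oxoethyl)benzoate | COC(=O)c1c(CC=O)cc(OC)cc1OC | intermediate
7 | 6,8-dimethoxy-1H-isochromen-1-one | COc1cc2C=COC(=O)c2c(OC)c1 | intermediate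
8 | methyl (2R)-oxirane-2-carboxylate | COC(=O)[C@H]1CO1 | starting material
9 | hexylmagnesium bromide | CCCCCC[Mg]Br | starting material
10 | bromomagnesium alkoxide of methyl (2R)-2-hydroxynonanoate | CCCCCCC[C@@H](O[Mg]Br)C(=O)OC | intermediate
11 | methyl (2R)-2-(triethylsilyloxy)nonanoate | CCCCCCC[C@@H](O[Si](CC)(CC)CC)C(=O)OC | intermediate
12 | but-3-enylmagnesium bromide | C=CCC[Mg]Br | starting material
13 | (2R)-N-methoxy-N-methyl-2-(triethylsilyloxy)nonanamide | CCCCCCC[C@@H](O[Si](CC)(CC)CC)C(=O)N(C)OC | intermediate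
14 | (6R)-6-(triethylsilyloxy)tridec-1-en-5-one | CCCCCCC[C@@H](O[Si](CC)(CC)CC)C(=O)CCC=C | intermediate
15 | racemic 3-bromo-6,8-dimethoxyisochroman-1-one | COc1cc2CC(Br)OC(=O)c2c(OC)c1 | intermediate
16 | (3R)-6,8-dimethoxy-3-[(6R)-5-oxo-6-(triethylsilyloxy)tridecyl]isochroman-1-one | CCCCCCC[C@@H](O[Si](CC)(CC)CC)C(=O)CCCC[C@@H]1Cc2cc(OC)cc(OC)c2C(=O)O1 | intermediate
17 | (3R)-8-hydroxy-3-[(6R)-6-hydroxy-5-oxotridecyl]-6-methoxyisochroman-1-one | CCCCCCC[C@@H](O)C(=O)CCCC[C@@H]1Cc2cc(OC)cc(O)c2C(=O)O1 | target

**Step count**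
Total steps: 7. Longest linear sequence: 5 steps (1, 2, 3, 6, 7); the side‑chain branch is 4 steps (4, 5, 6, 7).

**Steps most likely to fail, with fallbacks**

Step 6. The cyclic bromide 15 can lose HBr back to 7 or ionise under the phosphate/silane conditions, the sense and level of induction on a lactone‑type electrophile are untested, and the base could epimerise the α‑silyloxy ketone. The fallback moves the coupling to the open‑chain series, which is the proven electrophile class, and closes the lactone afterwards. It sets out from aldehyde ester 6 (isolated by a cold NH4Cl quench in step 3 instead of the acid treatment) and olefin 14. Compound 6 adds acetyl bromide (cat. ZnBr2, CH2Cl2, 0 °C) to give racemic methyl 2-(2-acetoxy-2-bromoethyl)-4,6-dimethoxybenzoate F1. The same nickel‑hydride conditions (ligand enantiomer matched to the required 2R configuration) with 14 give methyl 2-[(2R,8R)-2-acetoxy-7-oxo-8-(triethylsilyloxy)pentadecyl]-4,6-dimethoxybenzoate F2. K2CO3 (0.2 equiv) in MeOH at 0 °C removes the acetate to give methyl 2-[(2R,8R)-2-hydroxy-7-oxo-8-(triethylsilyloxy)pentadecyl]-4,6-dimethoxybenzoate F3, which lactonises onto the neighbouring ester and comes back to the route at 16.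

Step 3. Formylation of the benzylic anion may over‑add, or the hindered, electron‑rich ester may lactonise slowly. The fallback installs the extra carbon as an ester and reduces it. It sets out from 4: LiN(i-Pr)2 (2.2 equiv, THF, −78 °C) then methyl chloroformate gives methyl 2-(2-methoxy-2-oxoethyl)-4,6-dimethoxybenzoate F4. i-Bu2AlH (1.05 equiv, toluene, −78 °C) reduces the unhindered aliphatic ester selectively to the aldehyde, coming back to the route at 6, which is cyclised to 7 with cat. p‑TsOH in toluene at 80 °C.

Step 7. BCl3 may attack the 6‑OMe or isomerise the free acyloin (enediol shift) once it is unmasked. The fallback demethylates before the coupling so that only fluoride is needed at the end. It sets out from 7: BCl3 (CH2Cl2, −78 → 0 °C) gives 8-hydroxy-6-methoxy-1H-isochromen-1-one F5. i-Pr3SiCl and imidazole in DMF give 6-methoxy-8-(triisopropylsilyloxy)-1H-isochromen-1-one F6. HBr as in step 6 gives racemic 3-bromo-6-methoxy-8-(triisopropylsilyloxy)isochroman-1-one F7, and the nickel‑hydride coupling with 14 gives (3R)-6-methoxy-3-[(6R)-5-oxo-6-(triethylsilyloxy)tridecyl]-8-(triisopropylsilyloxy)isochroman-1-one F8. HF·pyridine in THF at 0 °C removes both silyl groups and comes back to the route at 17.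

**Further compounds**
F1 | step 6 | racemic methyl 2-(2-acetoxy-2-bromoethyl)-4,6-dimethoxybenzoate | COC(=O)c1c(CC(Br)OC(C)=O)cc(OC)cc1OC
F2 | step 6 | methyl 2-[(2R,8R)-2-acetoxy-7-oxo-8-(triethylsilyloxy)pentadecyl]-4,6-dimethoxybenzoate | CCCCCCC[C@@H](O[Si](CC)(CC)CC)C(=O)CCCC[C@@H](OC(C)=O)Cc1cc(OC)cc(OC)c1C(=O)OC
F3 | step 6 | methyl 2-[(2R,8R)-2-hydroxy-7-oxo-8-(triethylsilyloxy)pentadecyl]-4,6-dimethoxybenzoate | CCCCCCC[C@@H](O[Si](CC)(CC)CC)C(=O)CCCC[C@@H](O)Cc1cc(OC)cc(OC)c1C(=O)OC
F4 | step 3 | methyl 2-(2-methoxy-2-oxoethyl)-4,6-dimethoxybenzoate | COC(=O)Cc1cc(OC)cc(OC)c1C(=O)OC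
F5 | step 7 | 8-hydroxy-6-methoxy-1H-isochromen-1-one | COc1cc(O)c2C(=O)OC=Cc2c1
F6 | step 7 | 6-methoxy-8-(triisopropylsilyloxy)-1H-isochromen-1-one | COc1cc(O[Si](C(C)C)(C(C)C)C(C)C)c2C(=O)OC=Cc2c1
F7 | step 7 | racemic 3-bromo-6-methoxy-8-(triisopropylsilyloxy)isochroman-1-one | COc1cc(O[Si](C(C)C)(C(C)C)C(C)C)c2C(=O)OC(Br)Cc2c1
F8 | step 7 | (3R)-6-methoxy-3-[(6R)-5-oxo-6-(triethylsilyloxy)tridecyl]-8-(triisopropylsilyloxy)isochroman-1-one | CCCCCCC[C@@H](O[Si](CC)(CC)CC)C(=O)CCCC[C@@H]1Cc2cc(OC)cc(O[Si](C(C)C)(C(C)C)C(C)C)c2C(=O)O1
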